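**Retrosynthetic overview**
1. C3–Br and N1–C2 are disconnected together: 3-bromoindole ⇒ 2-(bromoethynyl)aniline. The ring closes through nitrogen while bromine moves 1,2 from the alkyne terminus to the future C3.
2. C(sp)–Br ⇒ C(sp)–SiMe3 (silicon-to-bromine exchange in the same flask). C3a–C3 ⇒ aryl iodide + trimethylsilylacetylene (Sonogashira).
3. Aryl iodide ⇒ 3,4-dibromoaniline by ortho iodination. N1, Br-5 and Br-6 are bought already in place.
4. Ring order: the benzene ring is bought. The pyrrole ring is the only ring made, in the last step.

Assumption: the target is planar and has no stereogenic element, so the achiral compound itself is the product asked for and no step needs stereocontrol.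

**Route**

Step 1
Reactants: 1 3,4-dibromoaniline
Product: 2 4,5-dibromo-2-iodoaniline
Conditions: NIS (1.02 equiv), AcOH, 20 °C, dark, 3 h; aq. Na2S2O3/NaHCO3 work-up, recrystallise
Reagents that add atoms: N-iodosuccinimide (NIS), O=C1CCC(=O)N1I
Why: Electrophilic aromatic iodination: NH2 directs ortho/para, the para site carries Br, and the ortho site between NH2 and Br is hindered, so the bulky iodine electrophile takes the open ortho position.

Step 2
Reactants: 2 4,5-dibromo-2-iodoaniline; 3 ethynyl(trimethyl)silane (trimethylsilylacetylene)
Product: 4 4,5-dibromo-2-[(trimethylsilyl)ethynyl]aniline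
Conditions: PdCl2(PPh3)2 (2 mol %), CuI (4 mol %), Et3N/THF 1:1, 3 (1.1 equiv), 20 °C, N2, 6 h
Reagents that add atoms: none
Why: Sonogashira coupling: at room temperature zerovalent palladium inserts into the aryl iodide far faster than into either aryl bromide, and the silyl cap prevents Glaser coupling and premature cyclisation while the free NH2 is tolerated.

Step 3
Reactants: 4 4,5-dibromo-2-[(trimethylsilyl)ethynyl]aniline
Product: 6 3,5,6-tribromo-1H-indole, via bromoalkyne 5 (not isolated)
Conditions: NBS (1.0 equiv), AgNO3 (10 mol %), acetone, 0 → 20 °C, dark, 2 h; then acetone off, (IPr)AuNTf2 (5 mol %; IPr = 1,3-bis(2,6-diisopropylphenyl)imidazol-2-ylidene), 4 Å MS, ClCH2CH2Cl (0.05 M), 60 °C; aq. NaHCO3 work-up, Et3N-deactivated silica, store cold and dark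
Reagents that add atoms: N-bromosuccinimide (NBS), O=C1CCC(=O)N1Br
Why: Proposed new method: aminative cycloisomerisation of a 1-bromoalkyne with 1,2-bromine shift; the known silver-catalysed silicon-to-bromine exchange first gives 5, and in its π-complex with the carbene-ligated monovalent gold cation the electronically preferred attack at the aryl-bearing carbon would need a four-membered ring while attack at the bromine-bearing carbon is polarity-mismatched and further slowed by the weakly nucleophilic dibromoaniline, so bromine can slip 1,2 to give a β-aryl-β-bromo gold vinylidene (stabilised by the strongly donating ligand) whose electrophilic carbene carbon lies in five-ring reach of the ortho NH2, N–C bond formation then gives a 2-aurated 3-bromoindolium, and N-to-C proton transfer (protodeauration) releases aromatic 6 and the catalyst with no electrophilic bromine left to attack the new indole; the closest known reaction types are the gold-vinylidene cycloisomerisation of haloethynyl-biaryls with 1,2-halide shift (carbon nucleophile) and the vinylidene-type cycloisomerisation of 2-ethynylanilines (1,2-hydrogen shift), neither described for an N–H nucleophile on a bromoalkyne.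

**Compound list**
1 | 3,4-dibromoaniline | Nc1ccc(Br)c(Br)c1 | starting material
2 | 4,5-dibromo-2-iodoaniline | Nc1cc(Br)c(Br)cc1I | intermediate
3 | ethynyl(trimethyl)silane (trimethylsilylacetylene) | C#C[Si](C)(C)C | starting material
4 | 4,5-dibromo-2-[(trimethylsilyl)ethynyl]aniline | C[Si](C)(C)C#Cc1cc(Br)c(Br)cc1N | intermediate
5 | 4,5-dibromo-2-(bromoethynyl)aniline | BrC#Cc1cc(Br)c(Br)cc1N | intermediate
6 | 3,5,6-tribromo-1H-indole | Brc1cc2[nH]cc(Br)c2cc1Br | target

**Total step count:** 3. **Longest linear sequence:** 3.

**Steps most likely to fail**

Step 3 (the proposed new step).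
- Nitrogen may attack the bromine-bearing carbon directly, without migration. That gives the 2,5,6-tribromo isomer, recognised by a C3–H signal near 6.5 ppm in place of the C2–H doublet near 7.3 ppm.
- NBS may brominate the last free ortho position of the aniline during the first stage.
- Traces of water may hydrate the bromoalkyne.

The fallback uses known chemistry only. It sets out from 4 and comes back at 6. Heating 4 with CuI (2 equiv) in moist DMF at 100 °C brings about copper-promoted 5-endo-dig hydroamination with loss of the silyl group. This gives 5,6-dibromo-1H-indole F1. Treating it with NBS (1.0 equiv) in DMF at 0 °C in the dark brominates C3, by far the most nucleophilic position, and delivers 6.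

Step 1.
- Some iodination may occur at the hindered ortho site.
- Some di-iodination may occur.
- Either would cost yield and make purification harder.

The fallback replaces undirected substitution by amide-directed C–H activation. It sets out from 1 and comes back at 2. Ac2O in AcOH gives N-(3,4-dibromophenyl)acetamide F2. Pd(OAc)2 (5 mol %), TsOH·H2O (0.5 equiv) and NIS in toluene at 20 °C then form the six-membered palladacycle of divalent palladium, and only at the unhindered ortho C–H. Iodination there gives N-(4,5-dibromo-2-iodophenyl)acetamide F3. 6 M HCl in EtOH at reflux, followed by neutralisation, returns 2.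

Step 2.
- One of the aryl bromides may couple as well.
- Copper may trigger early ring closure.

The fallback drops cross-coupling in favour of halogen–metal exchange and one-carbon homologation. It sets out from 2 and comes back at 5.
- PhMgCl (1.05 equiv, THF, −30 °C) removes one N–H. iPrMgCl·LiCl (1.1 equiv, −25 °C) then exchanges only the iodine, giving chloro{2-[(chloromagnesio)amino]-4,5-dibromophenyl}magnesium F4.
- DMF followed by aq. NH4Cl gives 2-amino-4,5-dibromobenzaldehyde F5.
- Dimethyl (1-diazo-2-oxopropyl)phosphonate with K2CO3 in MeOH at 20 °C (Ohira–Bestmann homologation) gives 4,5-dibromo-2-ethynylaniline F6.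
- NBS with AgNO3 (10 mol %) in acetone brominates the alkyne C–H to give 5, which then enters the gold stage of step 3.

**Further compounds**
F1 | step 3 | 5,6-dibromo-1H-indole | Brc1cc2cc[nH]c2cc1Br
F2 | step 1 | N-(3,4-dibromophenyl)acetamide | CC(=O)Nc1ccc(Br)c(Br)c1
F3 | step 1 | N-(4,5-dibromo-2-iodophenyl)acetamide | CC(=O)Nc1cc(Br)c(Br)cc1I
F4 | step 2 | chloro{2-[(chloromagnesio)amino]-4,5-dibromophenyl}magnesium | Cl[Mg]Nc1cc(Br)c(Br)cc1[Mg]Cl
F5 | step 2 | 2-amino-4,5-dibromobenzaldehyde | Nc1cc(Br)c(Br)cc1C=O
F6 | step 2 | 4,5-dibromo-2-ethynylaniline | Nc1cc(Br)c(Br)cc1C#C
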